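The numbers in the tables are calculated with constants of no real substance, noise included.

The bis adduct is the product I follow, and it is what the runs read, so I weigh it against one lump: whatever else the starting material is or has become. These two amounts give the odds, bis adduct over the rest, and the zero of my scale is even odds of one, where the two stand equal.

| setting | eta | theta | zeta | Friday's | Wednesday's | Sunday's |
|---|---|---|---|---|---|---|
| starting material | 0.10 M | 0.10 M | 0.10 M | 0.10 M | 0.10 M | 0.10 M |
| reagent | 0.040 M | 0.12 M | 0.25 M | 0.0500 M | 0.200 M | 0.300 M |
| scavenger | 0.050 M | 0.050 M | 0.050 M | 0.0500 M | 0.0500 M | 0.0500 M |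
| capture agent | 0.10 M | 0.10 M | 0.10 M | 0.100 M | 0.100 M | 0.100 M |
| remark | run made earlier | run made earlier | run made earlier |  |  |  |
| time |  |  |  | 50 h | 50 h | 50 h |

| run | time / h | bis adduct / % |
|---|---|---|
| eta | 3.00 | 0 |
| eta | 8.00 | 2.5 |
| eta | 15.0 | 2.0 |
| eta | 25.0 | 3.0 |
| eta | 40.0 | 3.4 |
| theta | 3.00 | 0.7 |
| theta | 5.00 | 3.8 |
| theta | 10.0 | 6.6 |
| theta | 20.0 | 13.2 |
| theta | 40.0 | 16.4 |
| zeta | 3.00 | 4.7 |
| zeta | 5.00 | 9.7 |
| zeta | 10.0 | 17.6 |
| zeta | 20.0 | 26.3 |
| zeta | 40.0 | 31.8 |

(scatter of a reading: 1 percentage point)



- which of these holds the largest part of the starting material at the end of Friday's (single product / bis adduct / starting material)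
- which of these holds the largest part of the starting material at the end of Wednesday's (single product / bis adduct / starting material)
- which of these holds the largest part of the starting material at the end of Sunday's (single product / bis adduct / starting material)
- how much bis adduct is there at the end of Friday's, in percent of the starting material charged

I take the last reading of the two outer runs:

eta, 0.040 M of reagent: odds 0.0352
zeta, 0.25 M of reagent: odds 0.466
slope: 2.05 /M

I call this slope the odds gain, the odds won per molar of reagent at the last reading, with the other charges held as in these runs. The theta run tests it, since it played no part in the slope: the line gives 0.199 at 0.12 M, and its own reading gives 0.196.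

For Friday's flask, with c(reagent) = 0.0500 M:

odds = 0.0352 + 2.05 /M × (0.0500 M − 0.040 M) = 0.0557
bis adduct = odds / (one + odds) = 5.28%

I commit to 5.28%, give or take 1 percentage point, the scatter of one reading, and lean upward, since Friday's runs to 50 h, later than the last reading at 40.0 h. The odds do not divide the lump, so they leave open which species holds most.

The forecast gives 5% (from 3.5% to 6.5%) and names starting material, single product and single product for Friday's, Wednesday's and Sunday's, holding for the last two that “Bis stays below half, which leaves single product largest”.

The flask gives 5.74% on Friday's, and of the three species asked about, starting material holds the most there at 43.1%. Of the same three, bis adduct holds the most on Wednesday's at 29.0% and on Sunday's at 37.7%.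

    single product → side product (k = 0.0740 /h)
    single product + capture agent → trapped intermediate (k = 0.260 /M/h)
    starting material + reagent → single product + released group (k = 0.290 /M/h)
    scavenger + released group → scavenged by-product (k = 0.750 /M/h)
    reagent + single product → bis adduct + released group (k = 1.00 /M/h)
    starting material + released group ⇌ idle adduct, settled at all times (K = 350 /M)

Friday's odds stand at 0.0609 against my 0.0557, but Friday's flask has not come to rest. Between 50.0 h and 500 h its reagent falls from 33% to 0.353% of its charge, its side product grows from 14.5% to 26.7% of the starting material charged, and bis adduct reaches 7.09%, odds of 0.0763.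

Friday's flask with 0.085 M of reagent gets odds of 0.128 from the odds gain, so 11.3% bis adduct. The computed flask gives 12.4%.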